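**Remark on the chemistry (assumption).** The target has no stereocentre and no stereogenic double bond (the prenyl alkene carries two methyl groups), and the C3–C1' axis is not hindered enough to be configurationally stable. The compound is therefore achiral; "single enantiomer" is met by the compound itself and no step needs absolute stereocontrol.

**Compound numbers used throughout**

- 1: 2,4,6-trihydroxyacetophenone
- 2: 1-[2,4-bis(benzyloxy)-6-hydroxyphenyl]ethan-1-one
- 3: 2,4-dihydroxybenzaldehyde
- 4: 2,4-bis(benzyloxy)benzaldehyde
- 5: the 2'-hydroxychalcone from 2 and 4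
- 6: the racemic tetra-O-benzyl flavanone
- 7: the C3 aryl-λ3-iodane of 6 (not isolated)
- 8: the tetra-O-benzyl isoflavone
- 9: 5,7,2',4'-tetrahydroxyisoflavone
- 10: the target

## Analysis of the target

The target is an isoflavone: a 4H-chromen-4-one (benzo ring A = C4a, C5–C8, C8a; pyranone ring C = O1, C2, C3, C4) that carries a 2,4-dihydroxyphenyl ring B (C1'–C6') on C3. Ring A bears a free 5-OH, hydrogen-bonded to the C4 carbonyl, and a 3-methylbut-2-enyl (prenyl) ether on O7; C2, C6 and C8 are unsubstituted. There is no stereocentre and no atropisomerism, so the problem is one of connectivity and chemoselectivity only. The prenyl aryl ether is the most fragile group: acid cleaves it or cyclises it, heat triggers Claisen rearrangement, hydrogenolysis removes it, and electrophilic oxidants attack its trisubstituted alkene. The free phenols are easily oxidised, C2 of the chromone is open to conjugate attack by hydroxide, and the 2'-OH next to the C3–C1' bond closes onto neighbouring electrophilic carbons (benzofuran or coumaronochromone formation) in many open-chain or oxidised precursors. The two real difficulties are the C3–C1' bond, which joins an electron-rich, ortho-oxygenated arene to the α-carbon of the pyranone, and the distinction of four phenolic oxygens so that only O7 is prenylated under mild final conditions. The feature that invites the strategy is that C3–C1' lies next to the C2–O1 unit and that C1' has oxygen on both its ortho carbon (C2') and its para carbon (C4'). This is the ideal pattern for a 1,2-aryl shift through a phenonium ion, and it is the way nature brings ring B from C2 of a flavanone to C3.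

## Retrosynthetic reasoning

**10 ⇒ 9.** The O7–CH2 bond of the prenyl ether is cut last. The prenyl group cannot survive hydrogenolysis or an electrophilic oxidant, so it must enter after both. The forward step has to alkylate O7 only; this rests on the 7-OH being a vinylogous carboxylic acid (para to C4=O), far more acidic than the chelated 5-OH and the two ring-B phenols.

**9 ⇒ 8.** The four O–benzyl bonds are cut together. Benzyl is chosen because it withstands hydroxide, acetate, sulfonic acid and iodine(III), is removed in one neutral operation, and leaves the B-ring oxygens as strong donors, which the key step needs.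

**8 ⇒ 6 (through 7), the strategic cut.** The C3–C1' bond is not cut into two fragments; instead ring B is moved back from C3 to C2, which turns the isoflavone 8 into the isomeric flavanone 6. In the forward direction the C2–C1' bond is broken, the C3–C1' bond and the C2=C3 double bond are formed, and the skeleton changes from 2-aryl to 3-aryl. The cut is made here because every conventional way of forming C3–C1' needs two pre-oxidised partners or buys the bond in an arylacetic acid, whereas a 2-aryl precursor arises from an aldehyde by plain aldol chemistry. The forward reaction must oxidise C3 of 6 to a leaving group (iodane 7) and make the aryl shift beat elimination, solvent capture and A-ring migration. The ortho/para-dioxygenated ring B is what secures this.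

**6 ⇒ 5.** The O1–C2 bond is cut (retro-oxa-Michael), giving the 2'-hydroxychalcone 5. The stereocentre created at C2 in the forward sense may be racemic, since the key step erases it.

**5 ⇒ 2 + 4.** The Cα=Cβ bond is cut (retro-aldol condensation) into methyl ketone 2 and aldehyde 4, which has no α-hydrogen. All carbons of the target except the prenyl group are then present.

**2 ⇒ 1 and 4 ⇒ 3.** The benzyl ethers are removed to reach two cheap phenols. In 1 the strong hydrogen bond of one ortho OH to the acetyl group leaves exactly the OH free that later becomes O1.

## Alternatives that were turned down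

**Alternative 1: the textbook deoxybenzoin route.** Disconnection: the C4–C4a aryl–acyl bond and both bonds to C2, which is treated as a one-carbon insert. Forward key step: Friedel–Crafts (Houben–Hoesch type) acylation of phloroglucinol A1 with (2,4-dimethoxyphenyl)acetic acid A2 to the deoxybenzoin A3, ring closure with a formamide-derived C1 electrophile to 5,7-dihydroxy-2',4'-dimethoxyisoflavone A4, then O-demethylation to 9. Reasons for turning it down:
- It is the route most chemists would draw first, and every skeletal bond is made by classical electrophilic substitution; C3–C1' is simply bought in A2.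
- O2' must enter as a robust ether, because a free ortho phenol would lactonise at the acid stage and dehydrate to a 2-arylbenzofuran at the stage of A3.
- The methyl ethers then need a boron trihalide for removal, which the prenyl ether cannot survive, so the endgame is the same as here (9, then prenylation).
- The step count would be similar or slightly lower, but nothing in it answers the brief for a bold key step.

**Alternative 2: Suzuki–Miyaura coupling at C3–C1'.** Disconnection: C3–C1' into a C3 electrophile and an aryl nucleophile. Forward key step: palladium-catalysed coupling of 5,7-bis(benzyloxy)-3-iodochromone A5 (from 2 through an enaminone and iodocyclisation) with [2,4-bis(benzyloxy)phenyl]boronic acid A6 to give 8. Reasons for turning it down: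
- It is sound but standard.
- Both partners must be pre-oxidised (C–I and C–B), at a cost of two steps each.
- A6 is an ortho,para-dialkoxy arylboronic acid, the type most prone to protodeboronation.
- The coupling site is flanked by C4=O and the 2'-benzyloxy group.
- It reaches 8 in no fewer steps than the chosen route. It is kept as the fallback for the key step.

**Alternative 3: oxidative union of two nucleophilic carbons.** Disconnection: C3–C1' into two C–H bonds, C3–H of 5,7-dihydroxychromone A7 and C4–H of resorcinol A8. Forward key step: anodic or iodine(III)-mediated cross-dehydrogenative coupling of A7 with A8 to give 9 directly. Reasons for turning it down: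
- C3 of A7 is the α-carbon of a vinylogous ester and is less nucleophilic than C6 and C8 of its own phloroglucinol-type ring A, so the oxidised partner would be intercepted there.
- A8 is oxidised more easily than A7 and would mainly couple with itself or through oxygen.
- There is no close precedent for C3 selectivity on such a chromone. The route would be very short, but regio- and chemoselectivity would both be unsupported, so the risk would not sit in one defensible place.

Key step: step 5

## Route

**Step 1**
Reactants: 1 2,4,6-trihydroxyacetophenone
Product: 2 1-[2,4-bis(benzyloxy)-6-hydroxyphenyl]ethan-1-one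
Conditions: BnBr (2.05 equiv), K2CO3 (2.2 equiv), acetone, reflux
Reagents that add atoms: benzyl bromide, BrCc1ccccc1
Why: Williamson ether synthesis under acidity control: the 4-OH (para to the acetyl group) and one ortho OH are alkylated, while the last ortho OH stays locked in the hydrogen bond to the carbonyl and is weakly nucleophilic, so two equivalents of bromide should stop at the di-ether.

**Step 2**
Reactants: 3 2,4-dihydroxybenzaldehyde
Product: 4 2,4-bis(benzyloxy)benzaldehyde
Conditions: BnBr (2.3 equiv), K2CO3 (3 equiv), DMF, 60 °C
Reagents that add atoms: benzyl bromide, BrCc1ccccc1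
Why: Exhaustive Williamson etherification; the chelated 2-OH needs the dipolar solvent and warming, and the aldehyde is inert to carbonate.

**Step 3**
Reactants: 2 1-[2,4-bis(benzyloxy)-6-hydroxyphenyl]ethan-1-one; 4 2,4-bis(benzyloxy)benzaldehyde
Product: 5 (E)-1-[2,4-bis(benzyloxy)-6-hydroxyphenyl]-3-[2,4-bis(benzyloxy)phenyl]prop-2-en-1-one
Conditions: KOH (50% aq., 10 equiv), EtOH/THF, rt, 24–48 h; then 1 M HCl
Reagents that add atoms: none
Why: Claisen–Schmidt (crossed aldol) condensation: 4 has no α-hydrogen and 2 has a single enolisable position, so only one aldol is possible, and E1cB dehydration should give the conjugated E-alkene as the thermodynamic product; benzyl ethers are inert to hydroxide.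

**Step 4**
Reactants: 5 (E)-1-[2,4-bis(benzyloxy)-6-hydroxyphenyl]-3-[2,4-bis(benzyloxy)phenyl]prop-2-en-1-one
Product: 6 rac-5,7-bis(benzyloxy)-2-[2,4-bis(benzyloxy)phenyl]chroman-4-one
Conditions: NaOAc (5 equiv), EtOH, reflux
Reagents that add atoms: none
Why: Chalcone–flavanone isomerisation by intramolecular oxa-Michael addition (6-endo-trig) of the 2'-phenoxide; the 6'-benzyloxy group twists the enone out of the plane of ring A and so favours the closed form; C2 is formed as a racemate on purpose, because step 5 removes this stereocentre.

**Step 5**
Reactants: 6 rac-5,7-bis(benzyloxy)-2-[2,4-bis(benzyloxy)phenyl]chroman-4-one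
Product: 8 5,7-bis(benzyloxy)-3-[2,4-bis(benzyloxy)phenyl]-4H-chromen-4-one, via C3 aryliodanyl flavanone 7 (not isolated)
Conditions: PhI(OH)OTs (1.2 equiv), MeCN, 60 °C
Reagents that add atoms: [hydroxy(tosyloxy)iodo]benzene (HTIB), Cc1ccc(S(=O)(=O)OI(O)c2ccccc2)cc1 (its PhI(OTs) unit is carried by intermediate 7 only; no atom of it stays in 8)
Why: Acid-catalysed enolisation of the C4 ketone towards C3, its only α-position, and attack of the enol on iodine(III) should give the C3 iodane 7, formed as or equilibrated to the 2,3-trans isomer. In the trans-diaxial conformer the C2 aryl group is antiperiplanar to the C3–I bond, and the phenyl-λ3-iodanyl group is an exceptionally good leaving group, so ring B should displace iodobenzene by ipso attack of C1' on C3 through a bridged phenonium ion whose charge falls on C2', C4' and C6' and is taken up by the benzyloxy oxygens on C2' and C4'. Opening of the bridge on the C2 side leaves a cation at C2 that is an oxocarbenium ion of O1, and loss of H3 (directly, or after reversible capture of the water present and dehydration, as in the enzymatic path) gives the C2=C3 bond of the chromone. The closest known reaction type is the HTIB-induced oxidative 2,3-aryl migration of flavanones to isoflavones in acetonitrile, with the thallium(III) versions as further relatives; the step copies the isoflavone synthase reaction, which also oxidises C3 of a flavanone and moves ring B from C2 to C3. No ring is closed: the pyranone ring is kept, and only a transient spiro three-membered phenonium bridge (3-exo attack of the arene) is formed and opened. No stereocentre is created; the only one of 6 (C2) becomes sp2, which is why racemic 6 is sufficient. The step needs aryl migration to win over plain elimination to the 2-arylchromone, over solvent capture at C3 and over A-ring migration with ring contraction; the ortho/para-dialkoxy pattern of ring B gives the highest migratory aptitude available, and the non-nucleophilic solvent removes the ketalisation that opens the ring-contraction path. It also needs iodine(III) to attack the enol and not the electron-rich arene carbons C5', C6 and C8, which rests on near-stoichiometric reagent, acetonitrile instead of a fluoroalcohol and benzyl ethers instead of free phenols, and is the main risk.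

**Step 6**
Reactants: 8 5,7-bis(benzyloxy)-3-[2,4-bis(benzyloxy)phenyl]-4H-chromen-4-one
Product: 9 3-(2,4-dihydroxyphenyl)-5,7-dihydroxy-4H-chromen-4-one
Conditions: H2 (1 atm), 10% Pd/C, THF/MeOH, rt
Reagents that add atoms: none
Why: Catalytic hydrogenolysis of four benzyl aryl ethers; benzylic C–O cleavage should be much faster than hydrogenation of the vinylogous-ester C2=C3 bond, so the reaction is stopped after uptake of four equivalents of hydrogen.

**Step 7**
Reactants: 9 3-(2,4-dihydroxyphenyl)-5,7-dihydroxy-4H-chromen-4-one
Product: 10 3-(2,4-dihydroxyphenyl)-5-hydroxy-7-[(3-methylbut-2-en-1-yl)oxy]-4H-chromen-4-one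
Conditions: prenyl bromide (1.05 equiv), K2CO3 (1.0 equiv), DMF, 0 °C to rt; pH 6 phosphate buffer work-up
Reagents that add atoms: prenyl bromide (1-bromo-3-methylbut-2-ene), CC(C)=CCBr
Why: Acidity-controlled Williamson etherification: the 7-OH is a vinylogous carboxylic acid (para to C4=O, pKa about 7) and should be the only phenol ionised by one equivalent of carbonate, the 5-OH is held in the hydrogen bond to C4=O and the ring-B phenols (pKa about 9–10) stay protonated; SN2 at the primary allylic bromide in DMF favours O- over C-alkylation, and the buffered work-up spares the acid-labile prenyl ether.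

## Compound list

1 | 1-(2,4,6-trihydroxyphenyl)ethan-1-one (2,4,6-trihydroxyacetophenone) | CC(=O)c1c(O)cc(O)cc1O | starting material
2 | 1-[2,4-bis(benzyloxy)-6-hydroxyphenyl]ethan-1-one | CC(=O)c1c(O)cc(OCc2ccccc2)cc1OCc1ccccc1 | intermediate
3 | 2,4-dihydroxybenzaldehyde | O=Cc1ccc(O)cc1O | starting material
4 | 2,4-bis(benzyloxy)benzaldehyde | O=Cc1ccc(OCc2ccccc2)cc1OCc1ccccc1 | intermediate
5 | (E)-1-[2,4-bis(benzyloxy)-6-hydroxyphenyl]-3-[2,4-bis(benzyloxy)phenyl]prop-2-en-1-one | O=C(/C=C/c1ccc(OCc2ccccc2)cc1OCc1ccccc1)c1c(O)cc(OCc2ccccc2)cc1OCc1ccccc1 | intermediate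
6 | rac-5,7-bis(benzyloxy)-2-[2,4-bis(benzyloxy)phenyl]chroman-4-one (racemate, drawn without descriptor) | O=C1CC(c2ccc(OCc3ccccc3)cc2OCc2ccccc2)Oc2cc(OCc3ccccc3)cc(OCc3ccccc3)c21 | intermediate
7 | rac-2,3-trans-5,7-bis(benzyloxy)-2-[2,4-bis(benzyloxy)phenyl]-3-[phenyl(tosyloxy)-λ3-iodanyl]chroman-4-one (racemate, one enantiomer of the trans pair drawn) | O=C1[C@@H](I(OS(=O)(=O)c2ccc(C)cc2)c2ccccc2)[C@H](c2ccc(OCc3ccccc3)cc2OCc2ccccc2)Oc2cc(OCc3ccccc3)cc(OCc3ccccc3)c21 | intermediate (not isolated)
8 | 5,7-bis(benzyloxy)-3-[2,4-bis(benzyloxy)phenyl]-4H-chromen-4-one | O=c1c(-c2ccc(OCc3ccccc3)cc2OCc2ccccc2)coc2cc(OCc3ccccc3)cc(OCc3ccccc3)c12 | intermediate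
9 | 3-(2,4-dihydroxyphenyl)-5,7-dihydroxy-4H-chromen-4-one (2'-hydroxygenistein) | O=c1c(-c2ccc(O)cc2O)coc2cc(O)cc(O)c12 | intermediate
10 | 3-(2,4-dihydroxyphenyl)-5-hydroxy-7-[(3-methylbut-2-en-1-yl)oxy]-4H-chromen-4-one (achiral) | CC(C)=CCOc1cc(O)c2c(=O)c(-c3ccc(O)cc3O)coc2c1 | target

## Step count and risk

Total step count: 7. Longest linear sequence: 6 steps (steps 1, 3, 4, 5, 6, 7); step 2 is the one-step side branch.

**Step 5 (key step).** The most likely failure is loss of chemoselectivity of the iodine(III) reagent: electrophilic attack on the electron-rich arene carbons (C5' of ring B, C6 and C8 of ring A) would give diaryliodonium salts instead of the C3 iodane. A second failure mode is dehydrogenation without migration, if elimination outruns aryl participation. Fallback, setting out from 2 and coming back at 8: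
- Condensation of 2 with N,N-dimethylformamide dimethyl acetal should give the enaminone (E)-1-[2,4-bis(benzyloxy)-6-hydroxyphenyl]-3-(dimethylamino)prop-2-en-1-one F1.
- Iodine-induced cyclisation of F1 should give 5,7-bis(benzyloxy)-3-iodo-4H-chromen-4-one F2.
- The coupling partner would be made from commercial 4-bromoresorcinol by O-benzylation to 2,4-bis(benzyloxy)-1-bromobenzene F3, then bromine–lithium exchange and borylation to [2,4-bis(benzyloxy)phenyl]boronic acid F4.
- Suzuki–Miyaura coupling of F2 with F4 (Pd(dppf)Cl2, K2CO3, dioxane/water) returns to 8.

**Step 7.** The most likely failure is over-alkylation at O4' or O2' once some dianion forms, or C-prenylation at C6/C8 through the ambident 7-phenoxide. Fallback, setting out from 9 and coming back at 10: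
- Peracetylation (Ac2O, pyridine) should give 3-(2,4-diacetoxyphenyl)-4-oxo-4H-chromene-5,7-diyl diacetate F5.
- Thiolysis of the most activated ester (PhSH, imidazole, NMP, 0 °C) should free only the 7-OH, giving 3-(2,4-diacetoxyphenyl)-7-hydroxy-4-oxo-4H-chromen-5-yl acetate F6.
- Mitsunobu etherification with 3-methylbut-2-en-1-ol (PPh3, DIAD, THF) should give 3-(2,4-diacetoxyphenyl)-7-[(3-methylbut-2-en-1-yl)oxy]-4-oxo-4H-chromen-5-yl acetate F7.
- Mild methanolysis (K2CO3, MeOH, 0 °C) returns to 10.

**Step 4.** The most likely failure is incomplete ring closure: the donor-substituted ring B lowers the electrophilicity of the β-carbon, so the isomerisation may be slow or stop at an equilibrium mixture. Fallback, setting out from 5 and coming back at 8, bypassing 6 and step 5: the same aryl shift is run on the open form with thallium(III) nitrate in methanol/trimethyl orthoformate, which should give the rearranged acetal rac-1-[2,4-bis(benzyloxy)-6-hydroxyphenyl]-2-[2,4-bis(benzyloxy)phenyl]-3,3-dimethoxypropan-1-one F8. Acid (HCl, MeOH/THF, reflux) then closes the pyranone ring with loss of two methanol molecules to give 8.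

**Step 6.** The most likely failure is over-reduction of the C2=C3 bond, or stalling when partly debenzylated material precipitates on the catalyst. Fallback, setting out from 8 and coming back at 9: non-reductive Lewis-acid debenzylation with BCl3 and pentamethylbenzene as cation scavenger (CH2Cl2, −78 °C). It makes no new compound.

## Further compounds

F1 | step 5 | (E)-1-[2,4-bis(benzyloxy)-6-hydroxyphenyl]-3-(dimethylamino)prop-2-en-1-one | CN(C)/C=C/C(=O)c1c(O)cc(OCc2ccccc2)cc1OCc1ccccc1
F2 | step 5 | 5,7-bis(benzyloxy)-3-iodo-4H-chromen-4-one | O=c1c(I)coc2cc(OCc3ccccc3)cc(OCc3ccccc3)c12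
F3 | step 5 | 2,4-bis(benzyloxy)-1-bromobenzene | Brc1ccc(OCc2ccccc2)cc1OCc1ccccc1
F4 | step 5 | [2,4-bis(benzyloxy)phenyl]boronic acid | OB(O)c1ccc(OCc2ccccc2)cc1OCc1ccccc1
F5 | step 7 | 3-(2,4-diacetoxyphenyl)-4-oxo-4H-chromene-5,7-diyl diacetate | CC(=O)Oc1ccc(-c2coc3cc(OC(C)=O)cc(OC(C)=O)c3c2=O)c(OC(C)=O)c1
F6 | step 7 | 3-(2,4-diacetoxyphenyl)-7-hydroxy-4-oxo-4H-chromen-5-yl acetate | CC(=O)Oc1ccc(-c2coc3cc(O)cc(OC(C)=O)c3c2=O)c(OC(C)=O)c1
F7 | step 7 | 3-(2,4-diacetoxyphenyl)-7-[(3-methylbut-2-en-1-yl)oxy]-4-oxo-4H-chromen-5-yl acetate | CC(C)=CCOc1cc(OC(C)=O)c2c(=O)c(-c3ccc(OC(C)=O)cc3OC(C)=O)coc2c1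
F8 | step 4 | rac-1-[2,4-bis(benzyloxy)-6-hydroxyphenyl]-2-[2,4-bis(benzyloxy)phenyl]-3,3-dimethoxypropan-1-one | COC(OC)C(C(=O)c1c(O)cc(OCc2ccccc2)cc1OCc1ccccc1)c1ccc(OCc2ccccc2)cc1OCc1ccccc1
F0 | step 6 | none | none
A1 | alternative 1 | phloroglucinol (benzene-1,3,5-triol) | Oc1cc(O)cc(O)c1
A2 | alternative 1 | (2,4-dimethoxyphenyl)acetic acid | COc1ccc(CC(=O)O)c(OC)c1
A3 | alternative 1 | 2-(2,4-dimethoxyphenyl)-1-(2,4,6-trihydroxyphenyl)ethan-1-one | COc1ccc(CC(=O)c2c(O)cc(O)cc2O)c(OC)c1
A4 | alternative 1 | 3-(2,4-dimethoxyphenyl)-5,7-dihydroxy-4H-chromen-4-one | COc1ccc(-c2coc3cc(O)cc(O)c3c2=O)c(OC)c1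
A5 | alternative 2 | 5,7-bis(benzyloxy)-3-iodo-4H-chromen-4-one | O=c1c(I)coc2cc(OCc3ccccc3)cc(OCc3ccccc3)c12
A6 | alternative 2 | [2,4-bis(benzyloxy)phenyl]boronic acid | OB(O)c1ccc(OCc2ccccc2)cc1OCc1ccccc1
A7 | alternative 3 | 5,7-dihydroxy-4H-chromen-4-one | O=c1ccoc2cc(O)cc(O)c12
A8 | alternative 3 | resorcinol (benzene-1,3-diol) | Oc1cccc(O)c1
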